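**Retrosynthetic overview**

1. The ethylene bridge is cut between its two CH2 groups (the benzylic CH2 of the 4-hydroxy-3-methoxyphenyl ring and the CH2 on C2 of the chromone). In the same retrosynthetic operation the O1–C2 bond of the pyranone ring is opened, which leads back to the silyl-protected vanillyl bromide 6 and the open-chain β-diketone 2.
2. Enabling feature: the pyranone ring atoms O1–C2=C3–C4=O are the cyclodehydrated form of a 1,3-diketone that carries an ortho-phenol on the fused benzene ring (the C8a–O1 oxygen). In the ring-opened form the CH2 on C2 is the terminal carbon of a β-diketone and becomes the most nucleophilic site of its trianion.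
3. Ring order: both benzene rings are bought (acetophenone 1, vanillin 3). The pyranone ring is the only ring made and closes last, inside the key step, by cyclodehydration of a 1,5-diarylpentane-1,3-dione; this ring closure mirrors the presumed biosynthesis of 2-(2-phenylethyl)chromones from a C6–C5–C6 diketone.
4. The acid that closes the ring also cleaves the phenol silyl ether, so the key step should deliver the target itself.

Key step: step 5

Remark: the target has no stereocentre and no stereogenic double bond, so it is achiral; the question of a single enantiomer does not arise and no step has to set or keep a configuration.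

**Route**

Step 1
Reactants: 1 1-(2-hydroxy-4,5-dimethoxyphenyl)ethan-1-one
Product: 2 1-(2-hydroxy-4,5-dimethoxyphenyl)butane-1,3-dione
Conditions: NaH (4 equiv), EtOAc (5 equiv), THF, reflux; then cold 1 M HCl to pH 5
Reagents that add atoms: ethyl acetate, CCOC(C)=O
Why: Crossed Claisen condensation in which the phenoxide–enolate dianion of 1 is C-acetylated by ethyl acetate and the irreversible deprotonation of the β-diketone drives the equilibrium; the cold, weakly acidic quench should avoid premature cyclodehydration, and 2 is expected as a mixture of diketone, enol and cyclic hemiketal tautomers that all give the same trianion later.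

Step 2
Reactants: 3 4-hydroxy-3-methoxybenzaldehyde (vanillin)
Product: 4 4-[(tert-butyldimethylsilyl)oxy]-3-methoxybenzaldehyde
Conditions: TBSCl (1.1 equiv), Et3N (1.5 equiv), DMAP (cat.), CH2Cl2, 0 °C to rt
Reagents that add atoms: tert-butyldimethylsilyl chloride, CC(C)(C)[Si](C)(C)Cl
Why: Silyl ether formation at the only OH group masks the acidic phenol proton that would quench the trianion of step 5, with a group that the acid of step 5 should remove again.

Step 3
Reactants: 4 4-[(tert-butyldimethylsilyl)oxy]-3-methoxybenzaldehyde
Product: 5 {4-[(tert-butyldimethylsilyl)oxy]-3-methoxyphenyl}methanol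
Conditions: NaBH4 (1 equiv), THF/MeOH, 0 °C, short reaction time
Reagents that add atoms: none
Why: Borohydride reduction of the aldehyde to the benzylic alcohol, run cold and briefly so that the base-sensitive aryl silyl ether should survive.

Step 4
Reactants: 5 {4-[(tert-butyldimethylsilyl)oxy]-3-methoxyphenyl}methanol
Product: 6 [4-(bromomethyl)-2-methoxyphenoxy](tert-butyl)dimethylsilane
Conditions: PBr3 (0.4 equiv), Et2O, 0 °C; cold NaHCO3 wash, used at once without chromatography
Reagents that add atoms: phosphorus tribromide, BrP(Br)Br
Why: Bromination of an electron-rich benzylic alcohol with PBr3 (displacement of the phosphite ester by bromide) is fast at 0 °C in ether, conditions under which the aryl silyl ether should stay intact.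

Step 5
Reactants: 2 1-(2-hydroxy-4,5-dimethoxyphenyl)butane-1,3-dione, 6 [4-(bromomethyl)-2-methoxyphenoxy](tert-butyl)dimethylsilane
Product: 10 2-[2-(4-hydroxy-3-methoxyphenyl)ethyl]-6,7-dimethoxy-4H-chromen-4-one (target), via trilithium diketone trianion 7 (not isolated), via silyl-protected diarylpentanedione 8 (not isolated), via silyl-protected chromone 9 (not isolated)
Conditions: 2 (1.2 equiv), LDA (3.7 equiv, commercial solution), THF, −78 to 0 °C; 6 (1.0 equiv), −78 to 0 °C; then 3 M HCl in MeOH, 60 °C (one pot)
Reagents that add atoms: none
Why: Three equivalents of LDA remove in turn the phenol proton, a proton of the central CH2 and a proton of the terminal methyl group of 2, and the carbanion formed last is the most basic and most nucleophilic site of trianion 7, so the SN2 reaction with the benzylic bromide 6 should take place at the terminal carbon and give, after protonation, the 1,5-diarylpentane-1,3-dione 8. The closest known reaction type is the terminal (γ) alkylation of β-diketone dianions and of o-hydroxyaryl β-diketone trianions with benzylic halides. Methanolic HCl then closes the pyranone ring by attack of the phenol oxygen on the C3 carbonyl carbon of the diketone (6-exo-trig addition to give the 2-hydroxychroman-4-one hemiketal) followed by loss of water; this is the classical cyclodehydration of o-hydroxyaryl β-diketones to chromones and the same ring closure that the presumed biosynthesis applies to its diarylpentanoid diketone. The same acid should cleave the aryl silyl ether of 9 by methanolysis, so no separate deprotection is planned. No stereocentre is formed. The selectivity needed is C-alkylation at the terminal carbon over the central carbon and over the three oxygens, which is secured by the order of deprotonation, by the lithium counter-ion in THF that keeps the phenoxide and enolate oxygens unreactive, and by using the bromide as the limiting reagent to suppress a second alkylation.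

**Compound list**

1 | 1-(2-hydroxy-4,5-dimethoxyphenyl)ethan-1-one | CC(=O)c1cc(OC)c(OC)cc1O | starting material
2 | 1-(2-hydroxy-4,5-dimethoxyphenyl)butane-1,3-dione | CC(=O)CC(=O)c1cc(OC)c(OC)cc1O | intermediate
3 | 4-hydroxy-3-methoxybenzaldehyde (vanillin) | COc1cc(C=O)ccc1O | starting material
4 | 4-[(tert-butyldimethylsilyl)oxy]-3-methoxybenzaldehyde | COc1cc(C=O)ccc1O[Si](C)(C)C(C)(C)C | intermediate
5 | {4-[(tert-butyldimethylsilyl)oxy]-3-methoxyphenyl}methanol | COc1cc(CO)ccc1O[Si](C)(C)C(C)(C)C | intermediate
6 | [4-(bromomethyl)-2-methoxyphenoxy](tert-butyl)dimethylsilane | COc1cc(CBr)ccc1O[Si](C)(C)C(C)(C)C | intermediate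
7 | trilithium trianion of 2 (phenoxide and bis-enolate) | [Li+].[Li+].[Li+].C=C([O-])C=C([O-])c1cc(OC)c(OC)cc1[O-] | intermediate (not isolated)
8 | 5-{4-[(tert-butyldimethylsilyl)oxy]-3-methoxyphenyl}-1-(2-hydroxy-4,5-dimethoxyphenyl)pentane-1,3-dione | O=C(CCc1ccc(O[Si](C)(C)C(C)(C)C)c(OC)c1)CC(=O)c1cc(OC)c(OC)cc1O | intermediate (not isolated)
9 | 2-(2-{4-[(tert-butyldimethylsilyl)oxy]-3-methoxyphenyl}ethyl)-6,7-dimethoxy-4H-chromen-4-one | COc1cc(CCc2cc(=O)c3cc(OC)c(OC)cc3o2)ccc1O[Si](C)(C)C(C)(C)C | intermediate (not isolated)
10 | 2-[2-(4-hydroxy-3-methoxyphenyl)ethyl]-6,7-dimethoxy-4H-chromen-4-one | COc1cc(CCc2cc(=O)c3cc(OC)c(OC)cc3o2)ccc1O | target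

**Step count**

Total steps: 5. Longest linear sequence: 4 steps (3 → 4 → 5 → 6 → 10); the second branch (1 → 2) has 1 step before the convergent key step.

**Steps most likely to fail**

1. Step 5. Proton transfer between trianion 7 and the monoalkylated dianion may lead to a second alkylation, alkylation may stray to the central carbon or to oxygen, and methanolysis of the silyl ether may stay incomplete. The fallback sets out from 2 and comes back to the route at 10. It closes the ring first and forms the bridge bond by condensation instead of alkylation. Diketone 2 is cyclodehydrated (cat. H2SO4, AcOH, 100 °C) to 6,7-dimethoxy-2-methyl-4H-chromen-4-one F1. The vinylogously acidic C2-methyl group of this chromone is condensed with commercial 4-(benzyloxy)-3-methoxybenzaldehyde (COc1cc(C=O)ccc1OCc1ccccc1; NaOEt, EtOH, rt) to give (E)-2-[4-(benzyloxy)-3-methoxystyryl]-6,7-dimethoxy-4H-chromen-4-one F2. Hydrogenation (H2 1 atm, Pd/C, EtOAc/MeOH, rt) should saturate the styryl double bond and cleave the benzyl ether in one operation to give 10.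

2. Step 4. The electron-rich benzylic bromide may alkylate itself or hydrolyse during isolation, and adventitious HBr may cleave the silyl ether. The fallback sets out from 4 (with 2) and comes back at 10. It avoids the halide by using the aldehyde as the electrophile. Trianion 7, made from 2 as in step 5, is treated with aldehyde 4; terminal aldol addition should give racemic 5-{4-[(tert-butyldimethylsilyl)oxy]-3-methoxyphenyl}-5-hydroxy-1-(2-hydroxy-4,5-dimethoxyphenyl)pentane-1,3-dione F3, which is not isolated and whose carbinol centre is lost in the next operation. Methanolic HCl at 60 °C should close the pyranone ring, dehydrate the benzylic alcohol and remove the silyl group to give (E)-2-(4-hydroxy-3-methoxystyryl)-6,7-dimethoxy-4H-chromen-4-one F4. Hydrogenation of the styryl double bond (H2 1 atm, Pd/C, EtOAc/MeOH, rt) gives 10.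

3. Step 1. The condensation may stall at the poorly soluble dianion of 1, self-condensation of ethyl acetate may consume the base, and the product may cyclodehydrate during acidic work-up. The fallback sets out from 1 and comes back at 2. It moves the acetyl group intramolecularly (Baker–Venkataraman rearrangement). Phenol 1 is acetylated (Ac2O, pyridine, DMAP cat., rt) to 2-acetyl-4,5-dimethoxyphenyl acetate F5. Treatment with t-BuOK (2.2 equiv) in THF at 0 °C to rt should transfer the acetyl group from oxygen to the ketone enolate carbon and give 2 after a cold, weakly acidic quench.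

**Further compounds**

F1 | step 5 | 6,7-dimethoxy-2-methyl-4H-chromen-4-one | Cc1cc(=O)c2cc(OC)c(OC)cc2o1
F2 | step 5 | (E)-2-[4-(benzyloxy)-3-methoxystyryl]-6,7-dimethoxy-4H-chromen-4-one | COc1cc(/C=C/c2cc(=O)c3cc(OC)c(OC)cc3o2)ccc1OCc1ccccc1
F3 | step 4 | 5-{4-[(tert-butyldimethylsilyl)oxy]-3-methoxyphenyl}-5-hydroxy-1-(2-hydroxy-4,5-dimethoxyphenyl)pentane-1,3-dione (racemic) | O=C(CC(O)c1ccc(O[Si](C)(C)C(C)(C)C)c(OC)c1)CC(=O)c1cc(OC)c(OC)cc1O
F4 | step 4 | (E)-2-(4-hydroxy-3-methoxystyryl)-6,7-dimethoxy-4H-chromen-4-one | COc1cc(/C=C/c2cc(=O)c3cc(OC)c(OC)cc3o2)ccc1O
F5 | step 1 | 2-acetyl-4,5-dimethoxyphenyl acetate | CC(=O)Oc1cc(OC)c(OC)cc1C(C)=O
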